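**Strategy.** Both halves are 7,8-dioxygenated 2-arylchromans of opposite C2 configuration, joined from C4 of the upper unit to C6 of the lower one. Ring C of each is made by one [3+3] annulation that exploits two mappings: O1–C2–C3 onto an enantiopure aryloxirane and C4–C4a–C8a onto an ortho-bromobenzyl sulfone of ring A. The sulfone reverses the polarity of C4, whose carbanion opens the oxirane at CH2 (C3–C4); the liberated C2 alkoxide is then arylated at C8a–Br under copper catalysis in the same flask (O1–C8a). Sulfinate loss gives flav-3-enes: one is dihydroxylated, the other becomes a C4 thioether electrophile for a trans-selective Friedel–Crafts union.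

Key step: step 7

Remark: flavan numbering (O1, C2, C3, C4, C4a, C5 to C8, C8a) is used for every chroman. CIP descriptors at C2, C3 and C4 change along the route as substituents change although the spatial arrangement is kept, so the SMILES strings are authoritative.
Remark: in steps 7 and 9 the two bond-forming events are run in one flask without isolation of the intermediate.

**Route**

Step 1
Reactants: 1 2-bromo-3-hydroxy-4-methoxybenzaldehyde
Product: 2 2-bromo-3,4-dihydroxybenzaldehyde
Conditions: BBr3 (2.5 equiv), CH2Cl2, −78 °C to rt; then H2O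
Reagents that add atoms: none
Why: Lewis-acid aryl methyl ether cleavage (BBr3 demethylation) should free the catechol without touching the aldehyde or the aryl bromide, so that ring A can carry hydrogenolysable benzyl ethers.

Step 2
Reactants: 2 2-bromo-3,4-dihydroxybenzaldehyde
Product: 3 3,4-bis(benzyloxy)-2-bromobenzaldehyde
Conditions: BnBr (2.3 equiv), K2CO3, DMF, 60 °C
Reagents that add atoms: benzyl bromide, BrCc1ccccc1
Why: Double Williamson etherification; the benzyl ethers should survive all later basic, oxidative and Lewis-acidic steps and fall in the final hydrogenolysis.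

Step 3
Reactants: 3 3,4-bis(benzyloxy)-2-bromobenzaldehyde
Product: 4 [3,4-bis(benzyloxy)-2-bromophenyl]methanol
Conditions: NaBH4, THF/MeOH, 0 °C
Reagents that add atoms: none
Why: Borohydride reduction of the aldehyde to the benzylic alcohol; aryl bromide and benzyl ethers are inert.

Step 4
Reactants: 4 [3,4-bis(benzyloxy)-2-bromophenyl]methanol
Product: 6 1,2-bis(benzyloxy)-3-bromo-4-[(phenylsulfonyl)methyl]benzene, via benzylic chloride 5 (not isolated)
Conditions: SOCl2, CH2Cl2, 0 °C; evaporate; PhSO2Na, n-Bu4NI (cat.), DMF, 60 °C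
Reagents that add atoms: sodium benzenesulfinate, [Na+].[O-]S(=O)c1ccccc1
Why: Chlorodehydroxylation followed by SN2 S-alkylation of the sulfinate should give the sulfone whose CH2 group becomes C4 and is acidified for the annulation.

Step 5
Reactants: 7 1-[4-(benzyloxy)phenyl]-2-bromoethan-1-one
Product: 9 (2R)-2-[4-(benzyloxy)phenyl]oxirane, via (R)-bromohydrin 8 (not isolated)
Conditions: (R)-2-methyl-CBS-oxazaborolidine (10 mol %), BH3·SMe2, THF, 0 °C; then 2 M NaOH, rt
Reagents that add atoms: none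
Why: Corey–Bakshi–Shibata reduction, with the aryl group as the large substituent, should set the carbinol centre (the future upper C2) as R; the intramolecular Williamson closure at CH2 leaves that centre untouched.

Step 6
Reactants: 7 1-[4-(benzyloxy)phenyl]-2-bromoethan-1-one
Product: 11 (2S)-2-[4-(benzyloxy)phenyl]oxirane, via (S)-bromohydrin 10 (not isolated)
Conditions: (S)-2-methyl-CBS-oxazaborolidine (10 mol %), BH3·SMe2, THF, 0 °C; then 2 M NaOH, rt
Reagents that add atoms: none
Why: The same Corey–Bakshi–Shibata reduction and Williamson closure with the enantiomeric catalyst should give the S epoxide that carries the future lower C2.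

Step 7
Reactants: 6 1,2-bis(benzyloxy)-3-bromo-4-[(phenylsulfonyl)methyl]benzene; 9 (2R)-2-[4-(benzyloxy)phenyl]oxirane
Product: 13 (2S)-7,8-bis(benzyloxy)-2-[4-(benzyloxy)phenyl]-4-(phenylsulfonyl)-3,4-dihydro-2H-chromene (both C4 epimers), via hydroxy sulfone 12 (not isolated)
Conditions: KN(SiMe3)2 (1.2 equiv), THF/DMPU, −78 °C, then 9, −78 to 45 °C; then CuI (20 mol %), 3,4,7,8-tetramethyl-1,10-phenanthroline (40 mol %), toluene, 110 °C (THF distilled off)
Reagents that add atoms: none
Why: The α-sulfonyl benzylic carbanion of 6 (C4, reversed in polarity from the normally electrophilic flavan C4) should open oxirane 9 by SN2 attack at the unsubstituted CH2 carbon, which forms C3–C4 and releases the C2 potassium alkoxide of 12; under copper catalysis this alkoxide then undergoes intramolecular Ullmann-type O-arylation at the neighbouring C8a–Br, which forms O1–C8a. The closest known reaction types are epoxide opening by metalated benzyl sulfones and tandem epoxide opening/copper-catalysed intramolecular C–O coupling of ortho-halo aryl nucleophiles. Ring C closes as a six-membered ring by intramolecular C–O coupling at the aryl carbon, so the whole operation is a formal [3+3] annulation. No bond to C2 is broken, so its configuration comes unchanged from the epoxide; the new C4 centre forms as an epimer mixture, which is irrelevant because step 8 destroys it. The step needs attack at the terminal and not the benzylic epoxide carbon, which the soft, hindered carbanion under Lewis-acid-free, DMPU-solvated potassium conditions should secure. It also needs ring closure before sulfinate loss and without aryne formation, which the favourable six-membered closure, the weakly basic medium and the absence of a hydrogen ortho to bromine should secure.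

Step 8
Reactants: 13 (2S)-7,8-bis(benzyloxy)-2-[4-(benzyloxy)phenyl]-4-(phenylsulfonyl)-3,4-dihydro-2H-chromene
Product: 14 (2S)-7,8-bis(benzyloxy)-2-[4-(benzyloxy)phenyl]-2H-chromene
Conditions: KOtBu (3 equiv), THF, 0 °C to rt, dark
Reagents that add atoms: none
Why: Base-mediated 1,2-elimination of benzenesulfinate (dehydrosulfonylation) across C3–C4 should give the styrene-type 2H-chromene; C2 should keep its configuration because deprotonation there would create an 8π pyranide anion and is therefore slow.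

Step 9
Reactants: 6 1,2-bis(benzyloxy)-3-bromo-4-[(phenylsulfonyl)methyl]benzene; 11 (2S)-2-[4-(benzyloxy)phenyl]oxirane
Product: 16 (2R)-7,8-bis(benzyloxy)-2-[4-(benzyloxy)phenyl]-4-(phenylsulfonyl)-3,4-dihydro-2H-chromene (both C4 epimers), via hydroxy sulfone 15 (not isolated)
Conditions: KN(SiMe3)2 (1.2 equiv), THF/DMPU, −78 °C, then 11, −78 to 45 °C; then CuI (20 mol %), 3,4,7,8-tetramethyl-1,10-phenanthroline (40 mol %), toluene, 110 °C
Reagents that add atoms: none
Why: The same tandem oxirane opening/copper-catalysed intramolecular Ullmann etherification as in step 7, now with the S epoxide, so that C2 of the lower unit is taken from the epoxide; the C4 epimers are again inconsequential.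

Step 10
Reactants: 16 (2R)-7,8-bis(benzyloxy)-2-[4-(benzyloxy)phenyl]-4-(phenylsulfonyl)-3,4-dihydro-2H-chromene
Product: 17 (2R)-7,8-bis(benzyloxy)-2-[4-(benzyloxy)phenyl]-2H-chromene
Conditions: KOtBu (3 equiv), THF, 0 °C to rt, dark
Reagents that add atoms: none
Why: Dehydrosulfonylation as in step 8, with C2 retained for the same reason.

Step 11
Reactants: 17 (2R)-7,8-bis(benzyloxy)-2-[4-(benzyloxy)phenyl]-2H-chromene
Product: 18 (2S,3R,4R)-7,8-bis(benzyloxy)-2-[4-(benzyloxy)phenyl]-3,4-dihydro-2H-chromene-3,4-diol (2,3-trans-3,4-cis)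
Conditions: K2OsO4·2H2O (2 mol %), N-methylmorpholine N-oxide (1.5 equiv), acetone/H2O, 0 °C to rt
Reagents that add atoms: N-methylmorpholine N-oxide, C[N+]1([O-])CCOCC1; water, O
Why: Upjohn dihydroxylation; osmium tetroxide should add suprafacially to the C3=C4 face anti to the C2 aryl group, which sets C3 and C4 together as the 2,3-trans-3,4-cis diol.

Step 12
Reactants: 18 (2S,3R,4R)-7,8-bis(benzyloxy)-2-[4-(benzyloxy)phenyl]-3,4-dihydro-2H-chromene-3,4-diol
Product: 19 cyclic 3,4-carbonate of 18 [(2S,3S,4R)-7,8-bis(benzyloxy)-2-[4-(benzyloxy)phenyl]chromane-3,4-diyl carbonate]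
Conditions: 1,1'-carbonyldiimidazole (1.5 equiv), THF, rt to 40 °C
Reagents that add atoms: 1,1'-carbonyldiimidazole, O=C(n1ccnc1)n1ccnc1
Why: Acyl transfer to the cis-diol should close the cis-fused five-membered carbonate, which masks both hydroxyls, withdraws electron density from the benzylic C4–O bond so that it should not ionise in step 15, and is removable by mild base.

Step 13
Reactants: 14 (2S)-7,8-bis(benzyloxy)-2-[4-(benzyloxy)phenyl]-2H-chromene
Product: 20 (2R,3S,4R)-7,8-bis(benzyloxy)-2-[4-(benzyloxy)phenyl]-3-bromo-3,4-dihydro-2H-chromen-4-ol (2,3-trans-3,4-trans)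
Conditions: N-bromosuccinimide (1.05 equiv), THF/H2O (4:1), 0 °C, dark
Reagents that add atoms: N-bromosuccinimide, O=C1CCC(=O)N1Br; water, O
Why: Bromohydrin formation; the bromonium ion should form on the face anti to the C2 aryl group and water should open it at benzylic C4 (cation stabilised by O1 and the para benzyloxy group) anti to bromine, which sets C3–Br trans to the aryl group.

Step 14
Reactants: 20 (2R,3S,4R)-7,8-bis(benzyloxy)-2-[4-(benzyloxy)phenyl]-3-bromo-3,4-dihydro-2H-chromen-4-ol
Product: 22 (2R,3S,4S)-7,8-bis(benzyloxy)-2-[4-(benzyloxy)phenyl]-4-(phenylsulfanyl)-3,4-dihydro-2H-chromen-3-ol (2,3-cis-3,4-trans), via cis-3,4-epoxide 21 (not isolated)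
Conditions: NaH (2.2 equiv), THF, 0 °C; then PhSH (1.2 equiv), 0 °C to rt
Reagents that add atoms: benzenethiol, Sc1ccccc1
Why: Intramolecular Williamson closure of the trans bromohydrin inverts C3 and so places the epoxide oxygen cis to the C2 aryl group, which fixes the 2,3-cis relationship of the upper unit; thiolate then opens the activated benzylic C4 by SN2 and installs the thiophilic leaving group.

Step 15
Reactants: 22 (2R,3S,4S)-7,8-bis(benzyloxy)-2-[4-(benzyloxy)phenyl]-4-(phenylsulfanyl)-3,4-dihydro-2H-chromen-3-ol; 19 cyclic 3,4-carbonate of 18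
Product: 23 hexa-O-benzyl (4→6)-linked biflavan with free upper 3-OH and lower 3,4-carbonate (upper unit 2,3-cis-3,4-trans; lower unit 2,3-trans-3,4-cis)
Conditions: AgBF4 (2.5 equiv), 19 (3 equiv, excess recovered), THF, 0 °C, dark; then aqueous NaHCO3
Reagents that add atoms: none
Why: Silver-promoted thiophilic ionisation of the C4–S bond should give the benzylic cation stabilised by O1 and the 7-benzyloxy group, which undergoes Friedel–Crafts alkylation at C6 of 19 (para to O1, ortho to the 7-benzyloxy group and less hindered than C5). In the 2,3-cis series the arene should enter anti to the axial C3 hydroxyl and set C4 as 3,4-trans, while the carbonate keeps the lower C4–O bond from ionising and the excess of 19 suppresses self-condensation through ring A of 22.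

Step 16
Reactants: 23 hexa-O-benzyl (4→6)-linked biflavan 3,4-carbonate
Product: 24 hexa-O-benzyl ether of the target (upper 3-OH and lower 3,4-diol free)
Conditions: K2CO3 (0.5 equiv), MeOH/THF, 0 °C to rt, argon
Reagents that add atoms: none
Why: Base-catalysed transesterification (methanolysis) of the cyclic carbonate should free the 3,4-cis diol without ionising benzylic C4 or epimerising any centre, while the phenols are still protected against base-promoted oxidation.

Step 17
Reactants: 24 hexa-O-benzyl ether of the target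
Product: 25 (2R,3R,4S)-2-(4-hydroxyphenyl)-4-[(2S,3R,4R)-3,4,7,8-tetrahydroxy-2-(4-hydroxyphenyl)-3,4-dihydro-2H-chromen-6-yl]-3,4-dihydro-2H-chromene-3,7,8-triol
Conditions: H2 (1 atm), Pd(OH)2/C, THF/MeOH, rt; filtration under argon, lyophilisation
Reagents that add atoms: none
Why: Catalytic hydrogenolysis of the six benzyl aryl ethers under neutral conditions; the secondary benzylic C4 hydroxyl and the interflavan bond should survive because no acid is present.

**Compound list**

1 | 2-bromo-3-hydroxy-4-methoxybenzaldehyde | O=Cc1ccc(OC)c(O)c1Br | starting material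
2 | 2-bromo-3,4-dihydroxybenzaldehyde | O=Cc1ccc(O)c(O)c1Br | intermediate
3 | 3,4-bis(benzyloxy)-2-bromobenzaldehyde | O=Cc1ccc(OCc2ccccc2)c(OCc2ccccc2)c1Br | intermediate
4 | [3,4-bis(benzyloxy)-2-bromophenyl]methanol | OCc1ccc(OCc2ccccc2)c(OCc2ccccc2)c1Br | intermediate
5 | 1,2-bis(benzyloxy)-3-bromo-4-(chloromethyl)benzene (not isolated) | ClCc1ccc(OCc2ccccc2)c(OCc2ccccc2)c1Br | intermediate
6 | 1,2-bis(benzyloxy)-3-bromo-4-[(phenylsulfonyl)methyl]benzene | O=S(=O)(Cc1ccc(OCc2ccccc2)c(OCc2ccccc2)c1Br)c1ccccc1 | intermediate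
7 | 1-[4-(benzyloxy)phenyl]-2-bromoethan-1-one | O=C(CBr)c1ccc(OCc2ccccc2)cc1 | starting material
8 | (1R)-1-[4-(benzyloxy)phenyl]-2-bromoethan-1-ol (not isolated) | O[C@@H](CBr)c1ccc(OCc2ccccc2)cc1 | intermediate
9 | (2R)-2-[4-(benzyloxy)phenyl]oxirane | C1O[C@@H]1c1ccc(OCc2ccccc2)cc1 | intermediate
10 | (1S)-1-[4-(benzyloxy)phenyl]-2-bromoethan-1-ol (not isolated) | O[C@H](CBr)c1ccc(OCc2ccccc2)cc1 | intermediate
11 | (2S)-2-[4-(benzyloxy)phenyl]oxirane | C1O[C@H]1c1ccc(OCc2ccccc2)cc1 | intermediate
12 | (1S)-1-[4-(benzyloxy)phenyl]-3-[3,4-bis(benzyloxy)-2-bromophenyl]-3-(phenylsulfonyl)propan-1-ol, both C3 epimers (not isolated) | O[C@@H](CC(c1ccc(OCc2ccccc2)c(OCc2ccccc2)c1Br)S(=O)(=O)c1ccccc1)c1ccc(OCc2ccccc2)cc1 | intermediate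
13 | (2S)-7,8-bis(benzyloxy)-2-[4-(benzyloxy)phenyl]-4-(phenylsulfonyl)-3,4-dihydro-2H-chromene, both C4 epimers | O1[C@H](c2ccc(OCc3ccccc3)cc2)CC(S(=O)(=O)c2ccccc2)c2ccc(OCc3ccccc3)c(OCc3ccccc3)c12 | intermediate
14 | (2S)-7,8-bis(benzyloxy)-2-[4-(benzyloxy)phenyl]-2H-chromene | O1[C@H](c2ccc(OCc3ccccc3)cc2)C=Cc2ccc(OCc3ccccc3)c(OCc3ccccc3)c12 | intermediate
15 | (1R)-1-[4-(benzyloxy)phenyl]-3-[3,4-bis(benzyloxy)-2-bromophenyl]-3-(phenylsulfonyl)propan-1-ol, both C3 epimers (not isolated) | O[C@H](CC(c1ccc(OCc2ccccc2)c(OCc2ccccc2)c1Br)S(=O)(=O)c1ccccc1)c1ccc(OCc2ccccc2)cc1 | intermediate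
16 | (2R)-7,8-bis(benzyloxy)-2-[4-(benzyloxy)phenyl]-4-(phenylsulfonyl)-3,4-dihydro-2H-chromene, both C4 epimers | O1[C@@H](c2ccc(OCc3ccccc3)cc2)CC(S(=O)(=O)c2ccccc2)c2ccc(OCc3ccccc3)c(OCc3ccccc3)c12 | intermediate
17 | (2R)-7,8-bis(benzyloxy)-2-[4-(benzyloxy)phenyl]-2H-chromene | O1[C@@H](c2ccc(OCc3ccccc3)cc2)C=Cc2ccc(OCc3ccccc3)c(OCc3ccccc3)c12 | intermediate
18 | (2S,3R,4R)-7,8-bis(benzyloxy)-2-[4-(benzyloxy)phenyl]-3,4-dihydro-2H-chromene-3,4-diol | O1[C@@H](c2ccc(OCc3ccccc3)cc2)[C@H](O)[C@H](O)c2ccc(OCc3ccccc3)c(OCc3ccccc3)c12 | intermediate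
19 | (2S,3S,4R)-7,8-bis(benzyloxy)-2-[4-(benzyloxy)phenyl]chromane-3,4-diyl carbonate (cyclic carbonate of 18) | O1[C@@H](c2ccc(OCc3ccccc3)cc2)[C@@H]3OC(=O)O[C@@H]3c2ccc(OCc4ccccc4)c(OCc4ccccc4)c12 | intermediate
20 | (2R,3S,4R)-7,8-bis(benzyloxy)-2-[4-(benzyloxy)phenyl]-3-bromo-3,4-dihydro-2H-chromen-4-ol | O1[C@H](c2ccc(OCc3ccccc3)cc2)[C@@H](Br)[C@H](O)c2ccc(OCc3ccccc3)c(OCc3ccccc3)c12 | intermediate
21 | (2R,3R,4R)-7,8-bis(benzyloxy)-2-[4-(benzyloxy)phenyl]-3,4-epoxychromane, epoxide oxygen cis to the 2-aryl group (not isolated) | O1[C@H](c2ccc(OCc3ccccc3)cc2)[C@@H]3O[C@@H]3c2ccc(OCc4ccccc4)c(OCc4ccccc4)c12 | intermediate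
22 | (2R,3S,4S)-7,8-bis(benzyloxy)-2-[4-(benzyloxy)phenyl]-4-(phenylsulfanyl)-3,4-dihydro-2H-chromen-3-ol | O1[C@H](c2ccc(OCc3ccccc3)cc2)[C@H](O)[C@@H](Sc2ccccc2)c2ccc(OCc3ccccc3)c(OCc3ccccc3)c12 | intermediate
23 | hexa-O-benzyl (4→6)-linked biflavan, upper unit (2R,3R,4R) with free 3-OH, lower unit (2S,3S,4R) as 3,4-carbonate | O1[C@H](c2ccc(OCc3ccccc3)cc2)[C@H](O)[C@@H](c2cc3c(c(OCc4ccccc4)c2OCc2ccccc2)O[C@@H](c2ccc(OCc4ccccc4)cc2)[C@@H]2OC(=O)O[C@H]32)c2ccc(OCc3ccccc3)c(OCc3ccccc3)c12 | intermediate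
24 | hexa-O-benzyl ether of the target, upper unit (2R,3R,4R), lower unit (2S,3R,4R) | O1[C@H](c2ccc(OCc3ccccc3)cc2)[C@H](O)[C@@H](c2cc3c(c(OCc4ccccc4)c2OCc2ccccc2)O[C@@H](c2ccc(OCc4ccccc4)cc2)[C@H](O)[C@@H]3O)c2ccc(OCc3ccccc3)c(OCc3ccccc3)c12 | intermediate
25 | (2R,3R,4S)-2-(4-hydroxyphenyl)-4-[(2S,3R,4R)-3,4,7,8-tetrahydroxy-2-(4-hydroxyphenyl)-3,4-dihydro-2H-chromen-6-yl]-3,4-dihydro-2H-chromene-3,7,8-triol | Oc1ccc([C@H]2Oc3c(ccc(O)c3O)[C@H](c3cc4c(c(O)c3O)O[C@@H](c3ccc(O)cc3)[C@H](O)[C@@H]4O)[C@H]2O)cc1 | target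

**Totals.** Total step count: 17. Longest linear sequence: 11 steps (steps 1, 2, 3, 4, 7, 8, 13, 14, 15, 16, 17).

**Steps most likely to fail**

1. Step 7 (and its twin, step 9). What may go wrong: the carbanion may attack the benzylic instead of the terminal oxirane carbon; the open-chain alkoxide may lose sulfinate to an E-styrene that can no longer cyclise; the copper etherification may be slow at the doubly ortho-substituted C–Br bond while most of the intermediate rests as the sulfonyl carbanion. Fallback, setting out from sulfone 6 and bromohydrin 8 (isolated by leaving out the NaOH treatment in step 5): silylation (TBSCl, imidazole, DMF) should give tert-butyl{(1R)-1-[4-(benzyloxy)phenyl]-2-bromoethoxy}dimethylsilane F1. Alkylation of the KN(SiMe3)2-derived carbanion of 6 with F1 (NaI cat., THF/DMPU, −78 °C to rt) has only one electrophilic carbon, which removes the regiochemical question, and should give the silyl ether of the hydroxy sulfone F2. n-Bu4NF in THF then liberates 12, which is now isolated and purified. Ring closure is carried out separately by palladium-catalysed intramolecular etherification (Pd(OAc)2, 2-(di-tert-butylphosphino)-1,1'-binaphthyl, Cs2CO3, toluene, 70 °C), and the route is rejoined at 13.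

2. Step 15. What may go wrong: self-alkylation of the cation through C6 of its own ring A (oligomers), attack at C5 instead of C6 of 19, and ionisation of C4–O bonds by the HBF4 that is formed. Fallback, setting out from bromohydrin 20: NaH in THF followed by methanol should open the cis-epoxide to (2R,3R,4S)-7,8-bis(benzyloxy)-2-[4-(benzyloxy)phenyl]-4-methoxy-3,4-dihydro-2H-chromen-3-ol F3. Acetylation (Ac2O, pyridine, DMAP) gives the 3-acetate F4. Oxophilic activation (TMSOTf cat., CH2Cl2, −78 °C) in the presence of 19 (3 equiv) then proceeds through a cis-fused acetoxonium ion that shields the face of the C3 oxygen, so the arene should enter trans and give the 3-O-acetyl biflavan carbonate F5. K2CO3 in MeOH removes acetate and carbonate together, and the route is rejoined at 24.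

3. Step 13. What may go wrong: bromonium formation on the face syn to the C2 aryl group, electrophilic bromination of ring A, and decomposition of the labile bromohydrin and of the epoxide derived from it. Fallback, setting out from chromene 14: hydroboration–oxidation (BH3·THF; NaOH, H2O2) should give the 2,3-trans alcohol (2R,3S)-7,8-bis(benzyloxy)-2-[4-(benzyloxy)phenyl]-3,4-dihydro-2H-chromen-3-ol F6. Dess–Martin oxidation gives the ketone (2R)-7,8-bis(benzyloxy)-2-[4-(benzyloxy)phenyl]chroman-3-one F7, which is used at once. LiBH(s-Bu)3 in THF at −78 °C should deliver hydride trans to the aryl group and give the 2,3-cis alcohol (2R,3R)-7,8-bis(benzyloxy)-2-[4-(benzyloxy)phenyl]-3,4-dihydro-2H-chromen-3-ol F8. Benzylic oxidation with DDQ in the presence of 2-ethoxyethanol (CH2Cl2, rt) gives the 4-(2-ethoxyethoxy) ether F9, which is coupled with 19 (3 equiv) under TMSOTf in CH2Cl2 at −78 °C. The route is rejoined at 23.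

Further compounds
F1 | step 7 | tert-butyl{(1R)-1-[4-(benzyloxy)phenyl]-2-bromoethoxy}dimethylsilane | CC(C)(C)[Si](C)(C)O[C@@H](CBr)c1ccc(OCc2ccccc2)cc1
F2 | step 7 | tert-butyldimethylsilyl ether of hydroxy sulfone 12 (1S, both sulfone-carbon epimers) | CC(C)(C)[Si](C)(C)O[C@@H](CC(c1ccc(OCc2ccccc2)c(OCc2ccccc2)c1Br)S(=O)(=O)c1ccccc1)c1ccc(OCc2ccccc2)cc1
F3 | step 15 | (2R,3R,4S)-7,8-bis(benzyloxy)-2-[4-(benzyloxy)phenyl]-4-methoxy-3,4-dihydro-2H-chromen-3-ol | O1[C@H](c2ccc(OCc3ccccc3)cc2)[C@H](O)[C@@H](OC)c2ccc(OCc3ccccc3)c(OCc3ccccc3)c12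
F4 | step 15 | (2R,3R,4S)-7,8-bis(benzyloxy)-2-[4-(benzyloxy)phenyl]-4-methoxy-3,4-dihydro-2H-chromen-3-yl acetate | O1[C@H](c2ccc(OCc3ccccc3)cc2)[C@H](OC(C)=O)[C@@H](OC)c2ccc(OCc3ccccc3)c(OCc3ccccc3)c12
F5 | step 15 | 3-O-acetate of biflavan carbonate 23 | O1[C@H](c2ccc(OCc3ccccc3)cc2)[C@H](OC(C)=O)[C@@H](c2cc3c(c(OCc4ccccc4)c2OCc2ccccc2)O[C@@H](c2ccc(OCc4ccccc4)cc2)[C@@H]2OC(=O)O[C@H]32)c2ccc(OCc3ccccc3)c(OCc3ccccc3)c12
F6 | step 13 | (2R,3S)-7,8-bis(benzyloxy)-2-[4-(benzyloxy)phenyl]-3,4-dihydro-2H-chromen-3-ol | O1[C@H](c2ccc(OCc3ccccc3)cc2)[C@@H](O)Cc2ccc(OCc3ccccc3)c(OCc3ccccc3)c12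
F7 | step 13 | (2R)-7,8-bis(benzyloxy)-2-[4-(benzyloxy)phenyl]chroman-3-one | O1[C@H](c2ccc(OCc3ccccc3)cc2)C(=O)Cc2ccc(OCc3ccccc3)c(OCc3ccccc3)c12
F8 | step 13 | (2R,3R)-7,8-bis(benzyloxy)-2-[4-(benzyloxy)phenyl]-3,4-dihydro-2H-chromen-3-ol | O1[C@H](c2ccc(OCc3ccccc3)cc2)[C@H](O)Cc2ccc(OCc3ccccc3)c(OCc3ccccc3)c12
F9 | step 13 | (2R,3R,4S)-7,8-bis(benzyloxy)-2-[4-(benzyloxy)phenyl]-4-(2-ethoxyethoxy)-3,4-dihydro-2H-chromen-3-ol | O1[C@H](c2ccc(OCc3ccccc3)cc2)[C@H](O)[C@@H](OCCOCC)c2ccc(OCc3ccccc3)c(OCc3ccccc3)c12
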